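1. 50.0% was my opening entry: Monday's G charge as a fraction of its E charge, the G ceiling. E + G → Z + D spends one G per D, and G is the limiting reagent in Monday's flask.

in all of them: E 0.20 M
- theta: G 0.057 M; temperature 0 °C; run made earlier
- eta: G 0.12 M; temperature 15 °C; run made earlier
- Monday's: G 0.100 M; temperature 25 °C; time 40 h
- Friday's: G 0.200 M; temperature 5 °C; time 40 h

| theta: time / h | theta: D / % | eta: time / h | eta: D / % |
|---|---|---|---|
| 2.00 | 8.9 | 3.00 | 47.5 |
| 5.00 | 13.6 | 6.00 | 56.9 |
| 10.0 | 20.2 | 10.0 | 59.9 |
| 15.0 | 24.6 | 12.0 | 59.1 |
| 20.0 | 26.8 | 15.0 | 58.8 |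
| 30.0 | 27.7 | 20.0 | 60.9 |

(each reading ± 0.5 percentage points)

- the winner by amount of D, in percent of the E charged; "neither" if no more than 2 percentage points parts them (Monday's / Friday's / neither)
- how much D is there at the end, in percent of the E charged: Monday's
- how much D is there at the end, in percent of the E charged: Friday's

- steps that have been proposed: G + Z <-> J; E + Z -> L; E + G -> Z + D; Z -> X

2. The ledger of G has three lines: free G, G held in J through G + Z ⇌ J, and G spent as D. The earlier runs closed on the last line. Theta's ceiling was 28.5% and its last reading 27.7%; eta's ceiling was 60.0% and its last reading 60.9%.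

3. Eta read 59.9% by 10.0 h at 15 °C. Monday's flask is warmer and runs longer, so I booked it at its ceiling, 50.0%.

4. Friday's ceiling is 100%, twice Monday's, but its E and G charges are equal, so both fall together and the last entries come slowly. I needed a pace, so I read one from theta. Between 5.00 h and 15.0 h, D rose by 0.0110 h⁻¹ as a fraction of the E charge. At the middle reading, 79.8% of the E charge was still E and 8.30% of it was G not yet spent, J counted in. Rise over their product gave a pace of 0.166 h⁻¹, as a reading.

5. Friday's flask has the same E charge, so the inverse of the fraction left grows from one by pace times time. After 40 h that left 0.131, which books 86.9% as D. Friday's is warmer than theta, so I took this as a lower mark, and it stands above Monday's ceiling.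

6. The forecast, lower than my mark, named Friday's, with 49% for Monday's and 76% for Friday's, holding that L “costs D directly”.

    G + Z ⇌ J, settled at all times (K = 260 M⁻¹, ΔH = −29.0 kJ mol⁻¹)
    E + Z → L (k = 1.40 M⁻¹ h⁻¹, Ea = 73.0 kJ mol⁻¹)
    E + G → Z + D (k = 2.00 M⁻¹ h⁻¹, Ea = 70.0 kJ mol⁻¹)
    Z → X (k = 3.70 h⁻¹, Ea = 88.0 kJ mol⁻¹)
    (constants at 5 °C)

Monday's ended at 50.0%, on its ceiling 50.0%, and Friday's at 91.5%, above my mark, so Friday's won. At 40.0 h Friday's ledger still showed 8.20% of its G free, and 2.42% of its E had gone to L. The neighbour flask, Friday's with 0.34 M of E, has a G ceiling of 58.8%; it ended at 58.8% of its E charge, with 0.0084% of its G left free.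

The earlier runs and the new flask are simulated with made-up constants, and the scatter is random.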